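- In a one-step world, with free catalyst never lost, substrate would decay pseudo-first-order and the fraction left would depend on catalyst charge times time, so I took that product as the clock for flasks of equal substrate charge.

| flask | substrate | free catalyst | remark | time |
|---|---|---|---|---|
| teal | 0.020 M | 1.1 mM | run made earlier |  |
| red | 0.020 M | 1.7 mM | run made earlier |  |
| ochre | 0.010 M | 0.76 mM | run made earlier |  |
| flask | 0.020 M | 0.76 mM |  | 4.0 h |

| run | time / h | substrate / % | target / % |
|---|---|---|---|
| teal | 0.333 | 83 | 17 |
| teal | 0.500 | 77 | 20 |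
| teal | 0.833 | 68 | 29 |
| teal | 1.33 | 58 | 39 |
| teal | 2.50 | 48 | 50 |
| teal | 4.00 | 37 | 58 |
| red | 0.250 | 80 | 19 |
| red | 0.833 | 57 | 39 |
| red | 1.33 | 50 | 49 |
| red | 2.00 | 37 | 56 |
| red | 3.00 | 33 | 65 |
| red | 4.00 | 27 | 69 |
| ochre | 0.333 | 86 | 12 |
| ochre | 0.667 | 76 | 23 |
| ochre | 1.00 | 69 | 29 |
| ochre | 2.00 | 55 | 44 |
| ochre | 4.00 | 39 | 57 |

(scatter of a reading: 1.5 percentage points)

* amount of substrate in percent of the substrate charged, at 25 min, 80 min and 4.0 h



- I tested the clock on the earlier runs: red at 0.833 h had 0.968 of the catalyst-time of teal at 1.33 h, and the two read 57 % and 58 %.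
- I kept 0.691 as the clock ratio, the free catalyst charge of the flask over that of teal; a flask time multiplied by it gave the matching teal time.
- For the start, I scaled the first teal reading by this ratio, which gave the flask a slope of 0.387 h⁻¹, so I reckoned 85.1 % of the substrate charged left at 25 min.
- That straight one-step decay predicted 59.7 % at 80 min and 21.3 % at 4.0 h, but teal bent away from it.
- Teal's matching times were 0.921 h and 2.76 h, and interpolation gave me 66.2 % and 46.1 %.
- My reckoned curve for the flask crossed 0.5 of the substrate charged near 3.28 h; teal still lost 11 percentage points over its last interval, so I drew no plateau by 4.0 h.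
- The forecast gave 85 %, 65.5 % and 42 %, holding that “the reaction is first order in catalyst”, and its last value lay below my 46.1 %.
- The flask gave 85.2 %, 66.7 % and 46.2 %.

    catalyst intermediate ⇌ free catalyst + target (K = 0.0150 M, k = 230 h⁻¹)
    catalyst intermediate → spent catalyst B (k = 0.570 h⁻¹)
    2 free catalyst → spent catalyst A (k = 230 M⁻¹ h⁻¹)
    substrate + free catalyst → catalyst intermediate (k = 620 M⁻¹ h⁻¹)

- Against my 46.1 % from the clock ratio 0.691, the flask held 46.2 % at 4.0 h. The flask's substrate half-life by capture on free catalyst was 1.5 h with the charges held fixed, but 8.0 h at 4.00 h, 5.44 times as long, when free catalyst stood at 18.4 % of the catalyst charged. Ochre shared the clock ratio with half the flask's substrate charge, yet it read 39 % at 4.00 h, lower than the flask by 7.2 points.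

The readings are simulated with constants of no real substance, noise included.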